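The route rests on cutting the O–C bond between the enol-ether oxygen on C10 of the dibenzo[b,f]oxepine and the methyl-bearing quaternary carbon of the dihydropyran. The terpenoid half then is the intact skeleton of the monoterpene ketone filifolone: its cyclobutanone carbon becomes the cyclobutane CH on C11, and its ring alkene is a latent tertiary cation beside the ring fusion. The key step, an acid-catalysed cycloisomerisation of an 11-(bicyclo[3.2.0]hept-3-en-6-yl)dibenzoxepin-10-one, adds the carbonyl oxygen across that alkene and so closes the pyran, sets the quaternary stereocentre and creates the C10=C11 enol ether in one operation. Resolved (1S,5S)-filifolone supplies the cyclobutane stereocentres.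

Key step: step 10

Remark: the C11 epimers of 13 and 15 and the two alkene isomers of 14 are carried as mixtures because C11 ends as a trigonal carbon, and commercial geranic acid may be used as its E/Z mixture because both isomers lead to vinylketene 8.

Step 1
Reactants: 1 2-(2-bromo-4-methoxyphenyl)acetic acid; 2 3-methoxyphenol
Product: 3 2-[4-methoxy-2-(3-methoxyphenoxy)phenyl]acetic acid
Conditions: CuI (10 mol%), N,N-dimethylglycine hydrochloride (30 mol%), Cs2CO3, 1,4-dioxane, 100 °C; then aq. HCl
Reagents that add atoms: none
Why: Copper-catalysed Ullmann diaryl ether coupling of the aryl bromide with the phenoxide should proceed with the acid present as its carboxylate, which is a far poorer nucleophile than the phenoxide; no stereocentre is formed.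

Step 2
Reactants: 3 2-[4-methoxy-2-(3-methoxyphenoxy)phenyl]acetic acid
Product: 4 3,7-dimethoxydibenzo[b,f]oxepin-10(11H)-one
Conditions: polyphosphoric acid, 80 °C
Reagents that add atoms: none
Why: Intramolecular Friedel–Crafts acylation should close the seven-membered ketone at the ring B carbon that is para to the methoxy group and ortho to the ether oxygen, the only other ortho site lying between two oxygen substituents and being more hindered.

Step 3
Reactants: 4 3,7-dimethoxydibenzo[b,f]oxepin-10(11H)-one
Product: 5 2-bromo-3,7-dimethoxydibenzo[b,f]oxepin-10(11H)-one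
Conditions: N-bromosuccinimide (1.0 equiv), MeCN, 0 °C, dark
Reagents that add atoms: N-bromosuccinimide, O=C1CCC(=O)N1Br
Why: Electrophilic aromatic bromination should take place at C2 of ring A (ortho to methoxy, para to the ether oxygen), because ring B is deactivated by the conjugated carbonyl and C4 lies between two oxygens; without acid the nuclear substitution should outpace α-bromination at C11.

Step 4
Reactants: 6 geranic acid [(2E)-3,7-dimethylocta-2,6-dienoic acid]
Product: 9 (±)-filifolone [cis-fused rac-4,7,7-trimethylbicyclo[3.2.0]hept-3-en-6-one], via mixed anhydride 7 (not isolated), via vinylketene 8 (not isolated)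
Conditions: Ac2O, NaOAc, reflux (about 140 °C)
Reagents that add atoms: none
Why: The mixed anhydride should lose acetic acid by γ-deprotonation to give vinylketene 8, whose intramolecular ketene–alkene [2+2] cycloaddition closes cyclopentene and cyclobutanone together; the cis ring fusion is the only one the tether allows, reversibility at this temperature favours the less strained fused regioisomer, and the product is racemic.

Step 5
Reactants: 9 (±)-filifolone; 10 (S)-N,S-dimethyl-S-phenylsulfoximine
Product: 11 β-hydroxysulfoximine of (1S,5S)-filifolone [(1S,5S)-6-endo-hydroxy-6-exo-{[(S)-N-methyl-S-phenylsulfonimidoyl]methyl}-4,7,7-trimethylbicyclo[3.2.0]hept-3-ene]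
Conditions: n-BuLi, THF, −78 °C (on 10); then 9, −78 °C; aq. NH4Cl; chromatography on silica
Reagents that add atoms: none
Why: 1,2-Addition of the lithiated sulfoximine to the cyclobutanone from the convex face should convert the two ketone enantiomers into diastereomeric β-hydroxysulfoximines (resolution of a ketone through covalent diastereomers); 11 is separated on silica from the diastereomer that derives from the (1R,5R)-ketone, and its configuration is to be assigned by X-ray crystallography.

Step 6
Reactants: 11 β-hydroxysulfoximine of (1S,5S)-filifolone
Product: 12 (1S,5S)-filifolone [(1S,5S)-4,7,7-trimethylbicyclo[3.2.0]hept-3-en-6-one]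
Conditions: toluene, 100 °C
Reagents that add atoms: none
Why: Thermal retro-addition (retro-aldol-type fragmentation of the β-hydroxysulfoximine) should release the enantiopure ketone and the reusable sulfoximine without touching the two ring-fusion stereocentres.

Step 7
Reactants: 5 2-bromo-3,7-dimethoxydibenzo[b,f]oxepin-10(11H)-one; 12 (1S,5S)-filifolone
Product: 13 aldol adduct, 2-bromo-11-[(1S,5S)-6-endo-hydroxy-4,7,7-trimethylbicyclo[3.2.0]hept-3-en-6-yl]-3,7-dimethoxydibenzo[b,f]oxepin-10(11H)-one (C11 epimers)
Conditions: TiCl4, Bu3N, CH2Cl2, −78 °C (on 5); then 12, −78 to −40 °C; aq. work-up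
Reagents that add atoms: none
Why: Titanium-mediated crossed aldol addition (soft enolisation of the aryl benzyl ketone, then addition to the strained and therefore electrophilic cyclobutanone) should give a chelated titanium aldolate that resists retro-aldol cleavage; attack from the convex face places the hydroxyl endo.

Step 8
Reactants: 13 aldol adduct
Product: 14 enone, 2-bromo-3,7-dimethoxy-11-[(1S,5S)-4,7,7-trimethylbicyclo[3.2.0]hept-3-en-6-ylidene]dibenzo[b,f]oxepin-10(11H)-one (E/Z mixture)
Conditions: Ph2S[OC(CF3)2Ph]2 (bis[α,α-bis(trifluoromethyl)benzyloxy]diphenylsulfurane), CH2Cl2, 0 °C to rt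
Reagents that add atoms: none
Why: Sulfurane-mediated dehydration of the tertiary β-hydroxy ketone should proceed by loss of the acidic C11 hydrogen (E1cB-like elimination) to the conjugated alkylidenecyclobutane, the only other β-hydrogen being at the bridgehead; either alkene geometry is acceptable.

Step 9
Reactants: 14 enone
Product: 15 ketone, 2-bromo-3,7-dimethoxy-11-[(1S,5R,6S)-4,7,7-trimethylbicyclo[3.2.0]hept-3-en-6-yl]dibenzo[b,f]oxepin-10(11H)-one (dibenzoxepinone on the endo face of C6; C11 epimers)
Conditions: SmI2 (2.2 equiv), THF–MeOH, −78 °C
Reagents that add atoms: none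
Why: Single-electron conjugate reduction of the aryl enone by SmI2 should end with protonation of C6 by methanol from the convex face, which sets the cyclobutane CH stereocentre with the dibenzoxepinone on the concave (endo) face; the aryl bromide and the isolated ring alkene should not be reduced at −78 °C.

Step 10
Reactants: 15 ketone
Product: 16 bromo dimethyl ether of the pentacyclic cyclol (the target skeleton with Br in place of prenyl and OMe in place of both OH)
Conditions: TfOH (10 mol%), 4 Å molecular sieves, CH2Cl2, −40 to 0 °C
Reagents that add atoms: none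
Why: Markovnikov protonation of the ring alkene (C3=C4 of the bicycloheptene) gives the tertiary carbocation at the methyl-bearing carbon, the C10 carbonyl oxygen captures it, and loss of the C11 proton from the resulting oxocarbenium ion leaves the tetrasubstituted enol ether, so both C11 epimers of 15 converge. The closest known reaction type is the Brønsted acid-catalysed intramolecular hydroalkoxylation (cycloisomerisation) of trisubstituted alkenes by phenol or enol oxygen, as in chroman formation from ortho-prenylphenols. The dihydropyran closes in the 6-exo-trig mode by O-attack on the cationic carbon. The new quaternary C–O stereocentre is controlled by the bicyclic framework: the ketone hangs from C6 on the concave face, so its oxygen can reach the cation only from that face and only the cis-fused pyran–cyclobutane can form. The step needs capture by oxygen to outrun 1,2-shift, proton loss and arene alkylation, which is secured by the six-membered geometry, by the fact that the possible Wagner–Meerwein shifts lead only to secondary cations, by the reversibility of proton loss, and by the electron-poor arene positions flanking C11. Chemoselectivity over the side chain is secured by design, since the aryl bromide stands in for the acid-labile prenyl group and both phenols are methyl ethers at this stage.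

Step 11
Reactants: 16 bromo dimethyl ether of the cyclol
Product: 17 prenylated dimethyl ether (the target with both phenols as methyl ethers)
Conditions: tributyl(3-methylbut-2-en-1-yl)stannane, Pd(PPh3)4 (5 mol%), LiCl, DMF, 100 °C
Reagents that add atoms: tributyl(3-methylbut-2-en-1-yl)stannane, CC(C)=CC[Sn](CCCC)(CCCC)CCCC
Why: Stille cross-coupling of the aryl bromide with the prenylstannane under zerovalent palladium catalysis should deliver the linear (α-coupled) prenyl group under neutral conditions that leave the enol ether untouched.

Step 12
Reactants: 17 prenylated dimethyl ether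
Product: 18 CNP0185814.1 (target)
Conditions: NaSEt (excess), DMF, 130 °C; then aq. NH4Cl
Reagents that add atoms: none
Why: Thiolate-mediated O-demethylation (SN2 attack at the methyl carbons) should free both phenols without acid, so that the prenyl group, the enol ether and the tertiary alkyl–oxygen bond survive.

**Compound list**

1 | 2-(2-bromo-4-methoxyphenyl)acetic acid | COc1ccc(CC(=O)O)c(Br)c1 | starting material
2 | 3-methoxyphenol | COc1cccc(O)c1 | starting material
3 | 2-[4-methoxy-2-(3-methoxyphenoxy)phenyl]acetic acid | COc1cccc(Oc2cc(OC)ccc2CC(=O)O)c1 | intermediate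
4 | 3,7-dimethoxydibenzo[b,f]oxepin-10(11H)-one | O=C1Cc2ccc(OC)cc2Oc2cc(OC)ccc21 | intermediate
5 | 2-bromo-3,7-dimethoxydibenzo[b,f]oxepin-10(11H)-one | O=C1Cc2cc(Br)c(OC)cc2Oc2cc(OC)ccc21 | intermediate
6 | geranic acid, (2E)-3,7-dimethylocta-2,6-dienoic acid | CC(C)=CCC/C(C)=C/C(=O)O | starting material
7 | acetic geranic mixed anhydride | CC(C)=CCC/C(C)=C/C(=O)OC(C)=O | intermediate (not isolated)
8 | vinylketene, (3Z)-3,7-dimethylocta-1,3,6-trien-1-one | O=C=C/C(C)=C\CC=C(C)C | intermediate (not isolated)
9 | (±)-filifolone, cis-fused racemic 4,7,7-trimethylbicyclo[3.2.0]hept-3-en-6-one | CC1=CCC2C1C(=O)C2(C)C | intermediate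
10 | (S)-N,S-dimethyl-S-phenylsulfoximine | CN=[S@@](C)(=O)c1ccccc1 | starting material
11 | β-hydroxysulfoximine of (1S,5S)-filifolone (6-endo-OH, 6-exo-CH2, S at sulfur) | CC1=CC[C@H]2[C@@H]1[C@](O)(C[S@@](=O)(=NC)c1ccccc1)C2(C)C | intermediate
12 | (1S,5S)-filifolone, (1S,5S)-4,7,7-trimethylbicyclo[3.2.0]hept-3-en-6-one | CC1=CC[C@H]2[C@@H]1C(=O)C2(C)C | intermediate
13 | aldol adduct, 6-endo-hydroxy, C11 epimers | O=C1c2ccc(OC)cc2Oc2cc(OC)c(Br)cc2C1[C@@]1(O)[C@@H]2C(C)=CC[C@@H]2C1(C)C | intermediate
14 | enone, 11-(bicycloheptenylidene) ketone, E/Z mixture | O=C1c2ccc(OC)cc2Oc2cc(OC)c(Br)cc2C1=C1[C@@H]2C(C)=CC[C@@H]2C1(C)C | intermediate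
15 | ketone with the dibenzoxepinone on the endo face of C6, C11 epimers (ring-fusion geometry as in 12; the C5 descriptor changes only through the CIP priorities) | O=C1c2ccc(OC)cc2Oc2cc(OC)c(Br)cc2C1[C@@H]1[C@@H]2C(C)=CC[C@@H]2C1(C)C | intermediate
16 | bromo dimethyl ether of the pentacyclic cyclol (all three cyclobutane hydrogens cis, pyran oxygen on the same face as C11) | Brc1cc2c(cc1OC)Oc1cc(OC)ccc1C1=C2[C@@H]2[C@H]3[C@H](CC[C@@]3(C)O1)C2(C)C | intermediate
17 | prenylated dimethyl ether of the cyclol | CC(C)=CCc1cc2c(cc1OC)Oc1cc(OC)ccc1C1=C2[C@@H]2[C@H]3[C@H](CC[C@@]3(C)O1)C2(C)C | intermediate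
18 | CNP0185814.1, 3,7-dihydroxy-2-prenyldibenzo[b,f]oxepine fused at C10–C11 to the cyclol dihydropyran | CC(C)=CCc1cc2c(cc1O)Oc1cc(O)ccc1C1=C2[C@@H]2[C@H]3[C@H](CC[C@@]3(C)O1)C2(C)C | target

**Step count and risks**

Total step count: 12. Longest linear sequence: 9 steps (steps 1, 2, 3, 7, 8, 9, 10, 11, 12; the filifolone branch through steps 4, 5, 6 is equally long).

Steps most likely to fail:

Step 7. The addition may not take place, or may revert on work-up, because the enolate carbon is secondary and benzylic and the carbonyl is flanked by a quaternary carbon; enolisation of 12 is a further drain. The fallback changes the donor from an enolate to a vinyl organometallic; it sets out from 5 (and 12) and comes back to the route at 14. Ketone 5 would be O-methylated (KN(SiMe3)2, THF–DMPU, −78 °C; Me2SO4) to 2-bromo-3,7,10-trimethoxydibenzo[b,f]oxepine F1. Iodination at C11 (N-iodosuccinimide, CH2Cl2, then Et3N) should give 2-bromo-11-iodo-3,7,10-trimethoxydibenzo[b,f]oxepine F2. Iodine–magnesium exchange (i-PrMgCl·LiCl, THF, −40 °C, under which the aryl bromide should exchange far more slowly), followed by LaCl3·2LiCl and ketone 12, should give the tertiary allylic alcohol (1S,5S)-6-(2-bromo-3,7,10-trimethoxydibenzo[b,f]oxepin-11-yl)-4,7,7-trimethylbicyclo[3.2.0]hept-3-en-6-endo-ol F3. Dilute aqueous HCl in THF should then ionise the allylic alcohol and hydrolyse the enol ether, delivering enone 14 directly.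

Step 9. Over-reduction of the ketone, reductive dimerisation, or protonation of C6 from the concave face may erode the yield or the configuration of the cyclobutane CH. The fallback replaces electron transfer by Lewis-acid-catalysed hydride transfer; it sets out from 14 and comes back to the route at 15. 1,4-Hydrosilylation (B(C6F5)3 2 mol%, Et3SiH 1.05 equiv, CH2Cl2, 0 °C) should deliver hydride to C6 from the convex face and give the triethylsilyl enol ether of 15 F4. Desilylation with Bu4NF/AcOH in THF should then return ketone 15.

Step 10. The tertiary cation may lose a proton to alkene isomers without closing, the cyclobutylcarbinyl system may undergo skeletal rearrangement, or the product enol ether may be hydrolysed by adventitious water. The fallback forms the same O–C bond through a bridged iodonium ion instead of a free carbocation; it sets out from 15 and comes back to the route at 16. Iodoetherification (N-iodosuccinimide, NaHCO3, CH2Cl2, −40 °C) should give the iodo cyclol F5, with iodine on the cyclopentane carbon next to the new C–O carbon and trans to the oxygen. Radical deiodination (Bu3SnH, AIBN, benzene, 80 °C) should then give 16, since the alkyl iodide reacts far faster than the aryl bromide.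

**Further compounds**

F1 | step 7 | 2-bromo-3,7,10-trimethoxydibenzo[b,f]oxepine | COC1=Cc2cc(Br)c(OC)cc2Oc2cc(OC)ccc21
F2 | step 7 | 2-bromo-11-iodo-3,7,10-trimethoxydibenzo[b,f]oxepine | COC1=C(I)c2cc(Br)c(OC)cc2Oc2cc(OC)ccc21
F3 | step 7 | (1S,5S)-6-(2-bromo-3,7,10-trimethoxydibenzo[b,f]oxepin-11-yl)-4,7,7-trimethylbicyclo[3.2.0]hept-3-en-6-endo-ol | COC1=C(c2cc(Br)c(OC)cc2Oc2cc(OC)ccc21)[C@@]1(O)[C@@H]2C(C)=CC[C@@H]2C1(C)C
F4 | step 9 | triethylsilyl enol ether of 15 | CC[Si](CC)(CC)OC1=C([C@@H]2[C@@H]3C(C)=CC[C@@H]3C2(C)C)c2cc(Br)c(OC)cc2Oc2cc(OC)ccc21
F5 | step 10 | iodo cyclol, 16 bearing iodine on the cyclopentane carbon next to the C–O carbon, trans to oxygen | Brc1cc2c(cc1OC)Oc1cc(OC)ccc1C1=C2[C@@H]2[C@H]3[C@H](C[C@H](I)[C@@]3(C)O1)C2(C)C
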